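**Retrosynthetic overview**
- Agehoustin E ⇒ 1-(2,6-dibromo-3,4,5-trimethoxyphenyl)-3-(2,4,5-trimethoxyphenyl)propynone. The ring oxygen O1 and the 5-OH both come from the two equivalent ortho C–Br bonds (Cu, hydroxide), so no protecting groups are needed and there is no regiochemical question.
- Ynone C(=O)–C(sp) bond ⇒ acyl anion (NHC Breslow intermediate of the dibromo aldehyde) + alkynyl cation equivalent (alkynyl(phenyl)iodonium salt). Two carbons that are both electrophilic in their parent reagents are joined.
- Dibromo aldehyde ⇐ 3,4,5-trimethoxybenzaldehyde (double bromination); iodonium salt ⇐ 2,4,5-trimethoxybenzaldehyde (one-carbon homologation to the alkyne, then PhI(III)).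
- Ring order: both benzene rings are bought; the only ring formed is the γ-pyranone, closed in the last step.

Assumption: the target has no stereocentre (achiral flavone), so there is no enantiomer to select and the route delivers the single constitution shown.

**Step 1**
Reactants: 1 3,4,5-trimethoxybenzaldehyde
Product: 2 2,6-dibromo-3,4,5-trimethoxybenzaldehyde
Conditions: NBS (2.3 equiv), TFA (cat.), MeCN, 25 → 60 °C, dark
Reagents that add atoms: N-bromosuccinimide, O=C1CCC(=O)N1Br
Why: Electrophilic aromatic bromination (SEAr): the only two free ring positions are equivalent and each is ortho/para to methoxy groups, so two equivalents of Br+ give a single dibromide while the aldehyde is untouched under non-aqueous acidic conditions.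

**Step 2**
Reactants: 3 2,4,5-trimethoxybenzaldehyde
Product: 4 1-ethynyl-2,4,5-trimethoxybenzene
Conditions: dimethyl (1-diazo-2-oxopropyl)phosphonate (1.3 equiv), K2CO3 (2 equiv), MeOH, 0 °C → rt
Reagents that add atoms: Ohira–Bestmann reagent, COP(=O)(OC)C(=[N+]=[N-])C(C)=O
Why: Seyferth–Gilbert homologation (Ohira–Bestmann variant): the diazomethylphosphonate anion released by methanolysis adds to the aldehyde, eliminates dimethyl phosphate in Horner–Wadsworth–Emmons fashion, and N2 loss with 1,2-H shift of the alkylidene carbene gives the terminal alkyne.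

**Step 3**
Reactants: 4 1-ethynyl-2,4,5-trimethoxybenzene
Product: 5 phenyl[(2,4,5-trimethoxyphenyl)ethynyl]iodonium 4-methylbenzenesulfonate
Conditions: PhI(OH)OTs (1.05 equiv), 4 Å MS, CH2Cl2, 0 °C → rt, dark; precipitate with Et2O, store at −20 °C
Reagents that add atoms: Koser's reagent [hydroxy(tosyloxy)iodo]benzene, Cc1ccc(cc1)S(=O)(=O)OI(O)c1ccccc1
Why: Koser alkynyliodonium synthesis: the λ3-iodane adds as an electrophile to the terminal carbon of the electron-rich aryl alkyne and loss of water gives the alkynyl(phenyl)iodonium tosylate (an alkynyl cation equivalent), the non-fluorinated solvent and low temperature keeping the iodane off the trimethoxyarene ring.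

**Step 4**
Reactants: 2 2,6-dibromo-3,4,5-trimethoxybenzaldehyde; 5 phenyl[(2,4,5-trimethoxyphenyl)ethynyl]iodonium 4-methylbenzenesulfonate
Product: 7 1-(2,6-dibromo-3,4,5-trimethoxyphenyl)-3-(2,4,5-trimethoxyphenyl)prop-2-yn-1-one, via Breslow enaminol 6 (not isolated)
Conditions: 2-(pentafluorophenyl)-6,7-dihydro-5H-pyrrolo[2,1-c][1,2,4]triazol-2-ium BF4 (20 mol%), TMEDA (1.2 equiv), toluene, −40 → 0 °C, 5 added in portions to premixed 2/catalyst/base
Reagents that add atoms: none
Why: NHC-catalysed C–H alkynylation of an aldehyde with an alkynyl(aryl)iodonium salt (a known reaction type, here stretched to a di-ortho-bromo aldehyde): the carbene turns the aldehyde carbon into the nucleophilic Breslow enaminol 6 (acyl anion equivalent), which attacks the alkynyl–I(III) carbon with loss of PhI, and collapse of the adduct releases the ynone and the carbene; the linear sp electrophile is the least demanding partner for the hindered donor, the aryl bromides are inert, and no stereocentre is formed.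

**Step 5**
Reactants: 7 1-(2,6-dibromo-3,4,5-trimethoxyphenyl)-3-(2,4,5-trimethoxyphenyl)prop-2-yn-1-one
Product: 10 agehoustin E (5-hydroxy-6,7,8-trimethoxy-2-(2,4,5-trimethoxyphenyl)-4H-chromen-4-one), via 1,3-diketone 8 (not isolated), via 5-bromoflavone 9 (not isolated)
Conditions: LiOH·H2O (5 equiv), DMSO/H2O 4:1, rt, 1 h; then Cu(acac)2 (10 mol%), N,N'-bis(4-hydroxy-2,6-dimethylphenyl)oxalamide (10 mol%), 80 → 100 °C; 1 M HCl work-up
Reagents that add atoms: lithium hydroxide, [Li+].[OH-]; water, O
Why: Proposed new method: a one-pot merger of three individually known events, namely (i) conjugate addition of hydroxide to the ynone (oxa-Michael hydration; carbonyl attack is blocked by the two ortho bromines) giving the enolate of diketone 8, (ii) Cu-catalysed intramolecular Ullmann-type O-arylation of that enolate onto one of the two equivalent ortho C–Br bonds to close the γ-pyranone of 9 (closest precedent: Cu-catalysed cyclisation of 1-(2-haloaryl)-1,3-diketones to chromones), and (iii) carbonyl-assisted Cu-catalysed hydroxylation of the remaining peri C–Br (closest precedent: Cu/oxalamide hydroxylation of aryl bromides with LiOH), the product then being protected as its chelated 5-phenoxide; the equivalence of the two bromines removes any regiochemical issue and no stereocentre arises.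

**Compound list**
1 | 3,4,5-trimethoxybenzaldehyde | COc1cc(C=O)cc(OC)c1OC | starting material
2 | 2,6-dibromo-3,4,5-trimethoxybenzaldehyde | O=Cc1c(Br)c(OC)c(OC)c(OC)c1Br | intermediate
3 | 2,4,5-trimethoxybenzaldehyde | O=Cc1cc(OC)c(OC)cc1OC | starting material
4 | 1-ethynyl-2,4,5-trimethoxybenzene | C#Cc1cc(OC)c(OC)cc1OC | intermediate
5 | phenyl[(2,4,5-trimethoxyphenyl)ethynyl]iodonium 4-methylbenzenesulfonate | COc1cc(OC)c(C#C[I+]c2ccccc2)cc1OC.Cc1ccc(cc1)S(=O)(=O)[O-] | intermediate
6 | Breslow enaminol from 2 and the triazolylidene catalyst (acyl anion equivalent) | OC(=C1N(c2c(F)c(F)c(F)c(F)c2F)N=C2CCCN12)c1c(Br)c(OC)c(OC)c(OC)c1Br | intermediate (not isolated)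
7 | 1-(2,6-dibromo-3,4,5-trimethoxyphenyl)-3-(2,4,5-trimethoxyphenyl)prop-2-yn-1-one | COc1cc(OC)c(C#CC(=O)c2c(Br)c(OC)c(OC)c(OC)c2Br)cc1OC | intermediate
8 | 1-(2,6-dibromo-3,4,5-trimethoxyphenyl)-3-(2,4,5-trimethoxyphenyl)propane-1,3-dione | COc1cc(OC)c(C(=O)CC(=O)c2c(Br)c(OC)c(OC)c(OC)c2Br)cc1OC | intermediate (not isolated)
9 | 5-bromo-6,7,8-trimethoxy-2-(2,4,5-trimethoxyphenyl)-4H-chromen-4-one | COc1cc(OC)c(-c2cc(=O)c3c(Br)c(OC)c(OC)c(OC)c3o2)cc1OC | intermediate (not isolated)
10 | agehoustin E, 5-hydroxy-6,7,8-trimethoxy-2-(2,4,5-trimethoxyphenyl)-4H-chromen-4-one | COc1cc(OC)c(-c2cc(=O)c3c(O)c(OC)c(OC)c(OC)c3o2)cc1OC | target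

**Step count**
Total: 5 steps. Longest linear sequence: 4 steps (3 → 4 → 5 → 7 → 10); the other branch is 1 → 2 → 7 → 10.

**Three steps most likely to fail, with fallbacks**

Step 4 (key coupling). The di-ortho-bromo aldehyde may form the Breslow intermediate too slowly, so that the carbene is consumed by the iodonium salt. The fallback sets out from compound 1, uses 5 unchanged, and comes back to the route at compound 10. Mono-bromination of 1 (NBS 1.05 equiv, MeCN, rt) gives 2-bromo-3,4,5-trimethoxybenzaldehyde F3, a mono-ortho-substituted aldehyde of the kind that is a reliable acyl anion donor. The same NHC alkynylation with 5 then gives 1-(2-bromo-3,4,5-trimethoxyphenyl)-3-(2,4,5-trimethoxyphenyl)prop-2-yn-1-one F4. Hydration and Cu-catalysed O-arylation (LiOH, Cu, DMSO/H2O) close it to 6,7,8-trimethoxy-2-(2,4,5-trimethoxyphenyl)-4H-chromen-4-one F5. The missing 5-oxygen is then installed by ketone-directed Ru(II)-catalysed C5–H oxygenation ([Ru(p-cymene)Cl2]2, K2S2O8, TFA/TFAA, 80 °C), which gives 6,7,8-trimethoxy-4-oxo-2-(2,4,5-trimethoxyphenyl)-4H-chromen-5-yl trifluoroacetate F6; aqueous work-up hydrolyses it to 10.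

Step 5 (one-pot cascade). Hot hydroxide may open the pyranone or cleave the diketone before the hindered second bromide is exchanged. The fallback sets out from compound 7 and comes back at compound 10. Only the first half is run under mild conditions (K2CO3, H2O, cat. CuI, DMF, 80 °C) and the 5-bromoflavone 9 is isolated. The bromide is then exchanged for methoxide (CuBr, NaOMe, MeOH/DMF, 110 °C) to give 5,6,7,8-tetramethoxy-2-(2,4,5-trimethoxyphenyl)-4H-chromen-4-one F7. Selective peri-demethylation with BCl3 (CH2Cl2, −78 → 0 °C) cleaves only the 5-OMe, which chelates boron together with the C4 carbonyl, and gives 10.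

Step 3 (iodonium salt). Koser's reagent may attack the electron-rich ring or give tosyloxyvinyl by-products. The fallback sets out from compound 4 and comes back at compound 5. The alkyne is silylated (n-BuLi, TMSCl, THF, −78 °C) to trimethyl[(2,4,5-trimethoxyphenyl)ethynyl]silane F1. Ipso-iododesilylation with PhIO/BF3·OEt2 (CH2Cl2, −20 → 0 °C; aq NaBF4) is steered to the silylated carbon by the β-silicon effect and gives phenyl[(2,4,5-trimethoxyphenyl)ethynyl]iodonium tetrafluoroborate F2. Anion exchange with aqueous sodium tosylate gives 5.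

**Further compounds**
F1 | step 3 | trimethyl[(2,4,5-trimethoxyphenyl)ethynyl]silane | COc1cc(OC)c(C#C[Si](C)(C)C)cc1OC
F2 | step 3 | phenyl[(2,4,5-trimethoxyphenyl)ethynyl]iodonium tetrafluoroborate | COc1cc(OC)c(C#C[I+]c2ccccc2)cc1OC.F[B-](F)(F)F
F3 | step 4 | 2-bromo-3,4,5-trimethoxybenzaldehyde | COc1cc(C=O)c(Br)c(OC)c1OC
F4 | step 4 | 1-(2-bromo-3,4,5-trimethoxyphenyl)-3-(2,4,5-trimethoxyphenyl)prop-2-yn-1-one | COc1cc(OC)c(C#CC(=O)c2cc(OC)c(OC)c(OC)c2Br)cc1OC
F5 | step 4 | 6,7,8-trimethoxy-2-(2,4,5-trimethoxyphenyl)-4H-chromen-4-one | COc1cc(OC)c(-c2cc(=O)c3cc(OC)c(OC)c(OC)c3o2)cc1OC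
F6 | step 4 | 6,7,8-trimethoxy-4-oxo-2-(2,4,5-trimethoxyphenyl)-4H-chromen-5-yl trifluoroacetate | COc1cc(OC)c(-c2cc(=O)c3c(OC(=O)C(F)(F)F)c(OC)c(OC)c(OC)c3o2)cc1OC
F7 | step 5 | 5,6,7,8-tetramethoxy-2-(2,4,5-trimethoxyphenyl)-4H-chromen-4-one | COc1cc(OC)c(-c2cc(=O)c3c(OC)c(OC)c(OC)c(OC)c3o2)cc1OC
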